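The constants used here belong to no real substance, and the outcome is calculated.

Solid E left over at the end, you say, must mean that dissolving holds this flask back; I read the leftover the other way, and here is my quick number.

E 0.50 M; Q 20 mM (held); time 10 h

    Q ⇌ J, rate k1*(csat - [J]) (k1 = 0.0015 s⁻¹, csat = 20 mM)
    E ⇌ L, rate k2*(cs2 - [L]) while solid is left; crystals form when [L] > cs2 (cs2 = 24 mM, k2 = 0.0052 s⁻¹)
    L + J → L.J (k3 = 0.0069 M⁻¹ s⁻¹)
    G ⇌ L.J, rate k4*(cs4 - [L.J]) while solid is left; crystals form when [L.J] > cs4 (cs4 = 0.093 M, k4 = 0.026 s⁻¹)
    2 L → L2 (k5 = 0.0012 M⁻¹ s⁻¹)

- percentages count the E that a species holds: one L2 counts as two
- L.J is meant together with its G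
- for a step with 2 of a species take k times the square, and two of it per event
- solid, in amounts per volume of the solution: E, G
- at the start none of J is dissolved
- at the start none of E is in solution
- run time (flask): 10 h

1. how much L.J and G together there is at 10 h, in percent of the E charged
2. the change that raises the amount of L.J and G together at 10 h, in percent of the E charged most ("none" if none brings more than 2 percentage points) (Friday's / Wednesday's / Saturday's / Tuesday's / none)
3. amount of L.J and G together at 10 h, in percent of the E charged, after Saturday's

- Friday's: doubling the solubility in step 4, all else as stated
- Wednesday's: doubling the dissolution coefficient of step 4, all else as stated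
- Saturday's: doubling the saturation concentration of Q, all else as stated
- Tuesday's: doubling the dissolution coefficient of step 2, all else as stated

Into a solution kept empty, the dissolving of E could deliver 899% of the charge by 10 h if the solid never ran out, so I take L to stand near its solubility after about 3.21 min. With L there, the loss of J to L is pseudo-first-order, and J has a lifetime τ against transfer and that loss together. I reckon τ first:

τ = 1 / (transfer coefficient + rate constant × solubility of L) = 10.0 min

Since τ is much shorter than the run, I take J to hold a steady level:

level of J = saturation concentration × transfer coefficient × τ = 18.0 mM

The rate of forming L.J at these two levels is D: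

D = rate constant × solubility of L × level of J = 10.7 mM h⁻¹

I call D the draw, and it gives the yield:

yield = D × time / E charged = 21.5%

That yield is far less than the dissolving could offer, so I expect solid E to remain at the end. Friday's and Wednesday's act between L.J and G, which are counted together, so I expect nothing from them. Tuesday's hurries a dissolving that already offers more than D takes, so I expect little. Saturday's doubles the level of J and so D, which gives 43.0%, and that is my choice.

The forecast gives 20.4%, Saturday's and 40%, holding that “L.J forms at a nearly steady rate”.

The flask as charged gives 20.5%; Saturday's is the best change, with 40.1%, a gain of 20 percentage points.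

This flask stands at 20.5% chiefly for want of time: left until 100 h, it holds 69.7%, an amount that takes 32.5 h at D, against the 10 h allowed. For the same charge stopped at 2.5 h, D gives 5.37%, and that neighbour flask holds 4.84%.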